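**Strategy.** Everything rests on the C3–C4 pair of ring A: an oxygenated carbon next to the gem-dimethyl quaternary carbon, the retron of a semipinacol shift. Ring A is therefore grown from a cyclopentanol. In the precursor, an A-nor hydrindene, C3 carries OH, an isopropenyl group (future C4 and its two methyls) and the ring B alkenyl carbon C5. Cobalt-hydride hydrogen-atom transfer and oxidation make C4 cationic, and C5 migrates from C3 to C4. One operation gives six-membered ring A, the C4 quaternary centre and the C3 ketone. The precursor arises from 2-methylcyclohexane-1,3-dione and acrolein through a desymmetrising carbene-catalysed benzoin reaction that sets C10.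

Key step: step 6

Remark: labdane numbering is used for all intermediates (in the A-nor compounds C3 is bonded directly to C5). The sense of induction in step 2 is assumed by analogy, and the commercial mirror-image precatalyst is used if it proves opposite.

Step 1
Reactants: 1 2-methylcyclohexane-1,3-dione; 2 acrolein
Product: 3 3-(1-methyl-2,6-dioxocyclohexyl)propanal
Conditions: H2O, rt
Reagents that add atoms: none
Why: Michael addition of the enolised 1,3-dione to acrolein should alkylate the central carbon and give the quaternary, still prochiral C10 with the C1–C2–C3 chain attached.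

Step 2
Reactants: 3 3-(1-methyl-2,6-dioxocyclohexyl)propanal
Product: 4 (3aS,7aR)-7a-hydroxy-3a-methylhexahydro-1H-indene-1,4(2H)-dione (cis-fused acyloin, C5-OH and C10-CH3 both β)
Conditions: (5aR,10bS)-2-(pentafluorophenyl)-5a,10b-dihydro-4H,6H-indeno[2,1-b][1,2,4]triazolo[4,3-d][1,4]oxazin-2-ium tetrafluoroborate (10 mol %), Et3N (10 mol %), toluene, rt
Reagents that add atoms: none
Why: Intramolecular crossed benzoin reaction, in which the carbene turns aldehyde carbon C3 into an acyl anion equivalent that adds 5-exo-trig to one of the two enantiotopic ketones; the chiral catalyst selects the ketone and so fixes C10 (S), and the short tether enforces the cis fusion at C5.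

Step 3
Reactants: 4 cis-fused acyloin
Product: 5 (3aS)-3a-methyl-2,3,5,6-tetrahydro-1H-indene-1,4(3aH)-dione (A-nor enedione, C3 ketone conjugated with C5=C6, free C9 ketone)
Conditions: SOCl2, pyridine, CH2Cl2, 0 °C
Reagents that add atoms: none
Why: Dehydration of the tertiary alcohol through its chlorosulfite (E2 elimination); C6 carries the only β-hydrogens (C10 is quaternary, C3 is a carbonyl carbon), so only the C5=C6 enone can form, and the C5 centre is erased on purpose.

Step 4
Reactants: 5 A-nor enedione
Product: 6 A-nor enone acetal (5 with C9 as 1,3-dioxolane, 10S)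
Conditions: ethane-1,2-diol, p-TsOH·H2O, 4 Å molecular sieves, rt
Reagents that add atoms: ethane-1,2-diol, OCCO
Why: Chemoselective acetalisation, in which the saturated C9 ketone should react much faster than the conjugated and less electrophilic C3 enone carbonyl, as is usual for bicyclic enediones of this kind.

Step 5
Reactants: 6 A-nor enone acetal; 7 isopropenylmagnesium bromide
Product: 8 A-nor bis-allylic carbinol (3β-hydroxy-3α-isopropenyl derivative of 6, 3R,10S)
Conditions: CeCl3 (anhydrous), THF, −78 °C; pH 7 buffer
Reagents that add atoms: none
Why: Organocerium 1,2-addition to the only free carbonyl, with the weakly basic, oxophilic reagent suppressing enolisation and 1,4-addition; attack should come from the α face opposite the C10 methyl group, although this C3 centre is erased in step 6.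

Step 6
Reactants: 8 A-nor bis-allylic carbinol
Product: 9 (10S)-4,4,10-trimethyl-Δ5(6)-octalin-3-one 9-ethylene acetal
Conditions: [N,N′-bis(3,5-di-tert-butylsalicylidene)-1,2-cyclohexanediaminato]cobalt (divalent cobalt, 5 mol %), N-fluoro-2,4,6-trimethylpyridinium triflate, PhSiH3, acetone, 0 °C to rt
Reagents that add atoms: none
Why: A cobalt hydride formed from the silane transfers a hydrogen atom to the terminal CH2 of the isopropenyl group, the tertiary C4 radical is captured and oxidised by the N-fluoropyridinium salt to a tertiary cation equivalent, and the C3–C5 bond shifts to C4 while the C3 hydroxyl collapses to the ketone. The reaction type is the hydrogen-atom-transfer-initiated radical-polar crossover semipinacol rearrangement of tertiary allylic alcohols, used here in its ring-expanding form. No ring is closed by cyclisation: the five-membered ring C1-C2-C3-C5-C10 becomes six-membered ring A by a 1,2-shift through a bridged three-membered (3-exo, cyclopropylcarbinyl-like) arrangement of C3, C4 and C5. No new stereocentre is formed, since the C3 carbinol centre is erased, C4 carries two equal methyl groups and C10 is untouched. The step needs migration of C5 and not of C2, secured by the much higher migratory aptitude of an alkenyl carbon over a primary alkyl carbon, and it needs hydrogen-atom transfer to the isopropenyl group and not to C5=C6, secured by the faster reaction of an unhindered 1,1-disubstituted alkene compared with a trisubstituted alkene next to a quaternary carbon. The near-neutral medium avoids the ionisation of the bis-allylic alcohol that a Brønsted acid would cause and spares the acetal.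

Step 7
Reactants: 9 ring-expanded ketone acetal
Product: 10 3β-alcohol of 9 (3S,10S)
Conditions: NaBH4, MeOH, 0 °C
Reagents that add atoms: none
Why: Borohydride reduction in which hydride should attack axially from the α face, away from the axial 4β and 10β methyl groups, to give the equatorial 3β-alcohol and set C3.

Step 8
Reactants: 10 3β-alcohol
Product: 12 3β-hydroxy-4,4,10β-trimethyl-trans-decalin-9-one (5α-H), via saturated acetal 11 (not isolated)
Conditions: Mn(dpm)3 (10 mol %), PhSiH3, t-BuOOH, i-PrOH, rt; then 2 M HCl, THF, rt
Reagents that add atoms: water, O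
Why: Radical (hydrogen-atom-transfer) alkene hydrogenation puts the first hydrogen on the accessible C6, and the tertiary C5 radical should take the second from the α face opposite the two axial β methyl groups, giving the more stable trans-decalin and setting C5; acid hydrolysis then frees the C9 ketone.

Step 9
Reactants: 12 trans-decalone
Product: 13 3β-hydroxy-11-nordriman-9-one (8α-CH3, 8β-H)
Conditions: LDA (2.3 equiv), THF, −78 to 0 °C; MeI (1.1 equiv), −78 °C to rt; then NaOMe, MeOH, rt
Reagents that add atoms: iodomethane, CI
Why: Enolate alkylation in which only C8 carries α-hydrogens (C10 is quaternary); base equilibration places the new methyl group equatorial (8α), free of the 1,3-diaxial clash with the C10 methyl group, which sets C8.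

Step 10
Reactants: 13 3β-hydroxy-11-nordriman-9-one
Product: 14 drim-9(11)-en-3β-ol
Conditions: Ph3PCH3Br, KOt-Bu (5 equiv each), toluene, 100 °C
Reagents that add atoms: methyltriphenylphosphonium bromide, C[P+](c1ccccc1)(c1ccccc1)c1ccccc1.[Br-]
Why: Wittig methylenation with excess ylide at high temperature is the established answer to hindered ketones, and any epimerisation at C8 beforehand returns the same equatorial epimer.

Step 11
Reactants: 14 drim-9(11)-en-3β-ol
Product: 15 9α,11-epoxydriman-3β-ol
Conditions: m-CPBA, NaHCO3, CH2Cl2, 0 °C
Reagents that add atoms: 3-chloroperbenzoic acid, OOC(=O)c1cccc(Cl)c1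
Why: Prilezhaev epoxidation should occur from the α face, opposite the axial C10 methyl group that flanks the alkene, so oxygen becomes axial (9α) and C11 equatorial (β), which sets C9 with the sense that direct carbon addition to the ketone would not give.

Step 12
Reactants: 15 9α,11-epoxydriman-3β-ol
Product: 16 13,14,15,16-tetranorlabd-11-ene-3β,9α-diol (C9 vinyl carbinol)
Conditions: Me3SI, n-BuLi (5 equiv each), THF, −10 °C to rt
Reagents that add atoms: trimethylsulfonium iodide, C[S+](C)C.[I-]
Why: One-carbon homologation of a terminal epoxide to an allylic alcohol, in which dimethylsulfonium methylide opens the epoxide at the CH2 carbon C11 and base-induced loss of dimethyl sulfide gives C11=C12; the C9–O bond is never broken, so C9 is retained.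

Step 13
Reactants: 16 vinyl carbinol diol
Product: 17 3β-acetoxy-13,14,15,16-tetranorlabd-11-en-9α-ol
Conditions: Ac2O, pyridine, DMAP (cat.), rt
Reagents that add atoms: acetic anhydride, CC(=O)OC(C)=O
Why: Selective acylation in which the secondary equatorial 3β-hydroxyl reacts, while the tertiary axial 9α-hydroxyl between C8 and quaternary C10 should stay free.

Step 14
Reactants: 17 3β-acetoxy vinyl carbinol; 18 4-bromofuran-2(5H)-one
Product: 20 3β-acetoxy-9α-hydroxylabd-13-en-16,15-olide (target, 3S,5S,8R,9R,10S), via B-alkyl-9-BBN borane 19 (not isolated)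
Conditions: 9-BBN-H (3 equiv), THF, rt to 50 °C; then 18, PdCl2(dppf) (5 mol %), AsPh3, Cs2CO3, DMF–H2O, rt
Reagents that add atoms: 9-borabicyclo[3.3.1]nonane (9-BBN-H), B1C2CCCC1CCC2 (its boron and bicycle stay only in 19)
Why: Anti-Markovnikov hydroboration places boron on terminal C12, and a B-alkyl Suzuki–Miyaura coupling with the activated β-bromobutenolide forms C12–C13; the mild base at room temperature should spare acetate and lactone, and no stereocentre is touched.

**Compound list**
1 | 2-methylcyclohexane-1,3-dione | CC1C(=O)CCCC1=O | starting material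
2 | acrolein | C=CC=O | starting material
3 | 3-(1-methyl-2,6-dioxocyclohexyl)propanal | CC1(CCC=O)C(=O)CCCC1=O | intermediate
4 | (3aS,7aR)-7a-hydroxy-3a-methylhexahydro-1H-indene-1,4(2H)-dione | C[C@]12CCC(=O)[C@@]1(O)CCCC2=O | intermediate
5 | (3aS)-3a-methyl-2,3,5,6-tetrahydro-1H-indene-1,4(3aH)-dione | C[C@]12CCC(=O)C1=CCCC2=O | intermediate
6 | A-nor enone acetal (C9 1,3-dioxolane of 5) | C[C@]12CCC(=O)C1=CCCC23OCCO3 | intermediate
7 | isopropenylmagnesium bromide | CC(=C)[Mg]Br | starting material
8 | A-nor bis-allylic carbinol (3β-OH, 3α-isopropenyl) | C[C@]12CC[C@@](O)(C(C)=C)C1=CCCC23OCCO3 | intermediate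
9 | (10S)-4,4,10-trimethyl-Δ5(6)-octalin-3-one 9-ethylene acetal | C[C@]12CCC(=O)C(C)(C)C1=CCCC23OCCO3 | intermediate
10 | 3β-alcohol of 9 | C[C@]12CC[C@H](O)C(C)(C)C1=CCCC23OCCO3 | intermediate
11 | saturated acetal (3β-OH, 5α-H, trans-decalin) | C[C@]12CC[C@H](O)C(C)(C)[C@@H]1CCCC23OCCO3 | intermediate
12 | 3β-hydroxy-4,4,10β-trimethyl-trans-decalin-9-one | C[C@]12CC[C@H](O)C(C)(C)[C@@H]1CCCC2=O | intermediate
13 | 3β-hydroxy-11-nordriman-9-one (8α-CH3) | C[C@]12CC[C@H](O)C(C)(C)[C@@H]1CC[C@@H](C)C2=O | intermediate
14 | drim-9(11)-en-3β-ol | C[C@]12CC[C@H](O)C(C)(C)[C@@H]1CC[C@@H](C)C2=C | intermediate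
15 | 9α,11-epoxydriman-3β-ol | C[C@]12CC[C@H](O)C(C)(C)[C@@H]1CC[C@@H](C)[C@]23CO3 | intermediate
16 | 13,14,15,16-tetranorlabd-11-ene-3β,9α-diol | C[C@]12CC[C@H](O)C(C)(C)[C@@H]1CC[C@@H](C)[C@]2(O)C=C | intermediate
17 | 3β-acetoxy-13,14,15,16-tetranorlabd-11-en-9α-ol | C[C@]12CC[C@H](OC(C)=O)C(C)(C)[C@@H]1CC[C@@H](C)[C@]2(O)C=C | intermediate
18 | 4-bromofuran-2(5H)-one | BrC1=CC(=O)OC1 | starting material
19 | B-(3β-acetoxy-9α-hydroxy-13,14,15,16-tetranorlabdan-12-yl)-9-BBN | C[C@]12CC[C@H](OC(C)=O)C(C)(C)[C@@H]1CC[C@@H](C)[C@]2(O)CCB1C2CCCC1CCC2 | intermediate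
20 | 3β-acetoxy-9α-hydroxylabd-13-en-16,15-olide | CC(=O)O[C@H]1CC[C@@]2(C)[C@@H](CC[C@@H](C)[C@]2(O)CCC2=CC(=O)OC2)C1(C)C | target

Total step count: 14. Longest linear sequence: 14 steps (from 1 to 20; 2, 7 and 18 are bought).

**Steps most likely to fail**

Step 6. The C3 hydroxyl may capture the C4 cation equivalent and form an epoxide, or hydrogen-atom transfer may go to the ring alkene, and either process could compete with the shift. The fallback makes the C4 cation from a leaving group instead of an alkene and sets out from 6. 2-Lithio-2-(methylseleno)propane (from 2,2-bis(methylseleno)propane and n-BuLi, THF, −78 °C) adds 1,2 to the C3 ketone to give the β-hydroxy selenide F1. AgBF4 on basic alumina in CH2Cl2 then turns selenium into a leaving group, and the same C5 shift should give 9, where the route is rejoined.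

Step 12. Attack of the ylide at the neopentyl carbon C11 may be slow, and base-induced isomerisation of the epoxide may take over. The fallback brings in C12–C16 as one nucleophile and sets out from 15. 3-Furylmethylmagnesium chloride with CuI (10 mol %) in THF opens the epoxide at C11 to give the furan diol F2. Ac2O in pyridine gives the furan acetate F3. Photooxygenation (O2, rose bengal, visible light, i-Pr2NEt, CH2Cl2, −78 °C) gives the γ-hydroxybutenolide F4 with the hydroxyl carbon next to C13. NaBH4 in EtOH followed by mild acid closes the lactone to 20, so steps 13 and 14 are bypassed.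

Step 10. The hindered ketone may enolise and the phosphorus ylide may add too slowly. The fallback is a two-stage Peterson olefination and sets out from 13. Me3SiCH2Li with CeCl3 (THF, −78 °C) adds from the α face to give the β-hydroxysilane F5, and KH in THF eliminates the silanolate to give 14, where the route is rejoined.

**Further compounds**
F1 | step 6 | β-hydroxy selenide (3β-OH, 3α-[2-(methylseleno)propan-2-yl] derivative of 6) | C[C@]12CC[C@@](O)(C(C)(C)[Se]C)C1=CCCC23OCCO3
F2 | step 12 | furan diol (15,16-epoxylabda-13(16),14-diene-3β,9α-diol) | C[C@]12CC[C@H](O)C(C)(C)[C@@H]1CC[C@@H](C)[C@]2(O)CCc1ccoc1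
F3 | step 12 | furan acetate (3-acetate of F2) | C[C@]12CC[C@H](OC(C)=O)C(C)(C)[C@@H]1CC[C@@H](C)[C@]2(O)CCc1ccoc1
F4 | step 12 | γ-hydroxybutenolide (16-hydroxy derivative of 20, both C16 epimers) | C[C@]12CC[C@H](OC(C)=O)C(C)(C)[C@@H]1CC[C@@H](C)[C@]2(O)CCC1=CC(=O)OC1O
F5 | step 10 | β-hydroxysilane (9β-OH, 9α-CH2SiMe3) | C[C@]12CC[C@H](O)C(C)(C)[C@@H]1CC[C@@H](C)[C@@]2(O)C[Si](C)(C)C
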